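**Remark on the chemistry:** the target has no stereocentre. Compounds 15 and 24 are racemic and the stilbenes 6, 7 and 9 are E/Z mixtures; both elements are erased later, so neither is controlled.

## Analysis of the target

Compound 28 is an 18-membered macrocycle of the bis(bibenzyl) type built from four six-membered carbocycles. Ring A, a 1,4-benzoquinone, is linked from A5 through a CH2CH2 bridge to ring B. Ring B is linked para through an ether oxygen to ring C, ring C through a second CH2CH2 bridge to ring D, and ring D meta through an ether oxygen back to A4. Ring C carries a free hydroxyl ortho to the ring B oxygen and para to its bridge. Ring A has four different substituents in fixed order: methoxy on A1, hydrogen on A2, aryloxy on A4, alkyl on A5, with carbonyls at A3 and A6. There is no stereocentre and the large ring is flexible, so the problems are regiochemical and chemoselective. The quinone is an oxidant and an acceptor, and its A1 methoxy and A4 aryloxy groups are vinylogous esters that amines, alkoxides and phenoxides can displace. The CH2 on A5 is acidified, and the ring C phenol is electron-rich. The plan rests on one feature: A3–A4–A5–A6 has the oxidation pattern of a cyclobutenedione with aryloxy and alkyl on its alkene carbons, and A1–A2 is a methoxyalkyne.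

## Retrosynthetic reasoning

**28 from 27.** The last bond cut is the O–Si bond on ring C. A triisopropylsilyl ether is chosen over a smaller silyl group because it must survive the warm aqueous acid that converts 15 into 17. It still falls to buffered fluoride, which brings no nucleophile, reductant or oxidant to the quinone.

**27 from 24.** Ring A is opened at A6–A1 and folded back to a four-membered ring by reconnecting A6 to A3. This is the only cut that splits ring A into two pieces in which all four substituents are already placed. The rearrangement delivers hydrogen to the inner alkyne carbon, and A2 is the only ring A carbon bearing hydrogen, so A1–A2 must be the alkyne. The gain is that the quinone appears in the last carbon–carbon bond formation, under neutral thermal conditions, with the macrocycle already closed. The forward step must open the cyclobutenone and close a six-membered ring in preference to a five-membered one.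

**24 from 19 and 22.** The bond between the carbinol carbon (future A3) and the alkyne is cut, giving dione 19 and acetylide 23 from alkyne 22. The two carbonyls of 19 differ. The one beside the aryloxy-bearing carbon is ketone-like; the other is the carbonyl of a vinylogous ester and is less electrophilic. Addition at the first gives the substitution pattern that 27 needs. Alkyne 22 is made from 20 and isolated, so that the acetylide solution holds no amine or alkoxide that could displace the ring D aryloxy group of 19.

**19 from 17.** The macrocycle is opened at the bond between the ring D oxygen and the four-membered ring. This closure is an acylation-type addition–elimination, forms no carbon–carbon bond, and makes an unstrained 18-membered ring. Using the alkoxy group of 16 directly as leaving group was considered and set aside: exchanging alkoxy for aryloxy on a vinylogous ester runs thermodynamically uphill. The vinylogous acid 17 is therefore activated as chloride 18, which makes the exchange downhill and fast.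

**17 from 15, and 15 from 12 and 13.** The bond between the four-membered ring and the ring B ethylene bridge is cut, giving squarate 13 and Grignard reagent 14 from bromide 12. One acid treatment of adduct 15 then does three jobs: rearrangement to dione 16, hydrolysis of the remaining vinylogous ester, and release of the ring D phenol.

**12 from 11 from 10.** These are functional group changes on the ring D–C–B chain. The primary alcohol is brominated first, under conditions that leave a phenol alone, and the ring C phenol is silylated afterwards.

**10 from 9, and 9 from 7 and 8.** One hydrogenation saturates the stilbene and removes the benzyl group that protected ring C through the copper-catalysed coupling. The ring B–O–ring C ether is cut into aryl bromide 7 and phenol 8, which brings ring B with its two-carbon chain in one piece.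

**7 from 2 and 4; 2 from 1; 4 from 3.** The ring C–ring D bridge is cut at the olefin, giving aldehyde 4 and phosphonium salt 2. The ring D oxygen is masked in the same flask as an acetal, which later falls in the acid step from 15 to 17.

## Alternatives that were turned down

**Alternative 1:** ring B is disconnected into a diene and an alkyne. The precursor A1 carries a 2-aryloxybuta-1,3-diene on the ring C oxygen and an ethynyl ketone on the ring A side chain. An intramolecular Diels–Alder reaction would form two carbon–carbon bonds, ring B as a cyclohexa-1,4-diene and the 18-membered ring, giving A2.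
- For it: it is the most bond-forming single step of all four plans, the donor-substituted diene and the ynone are electronically matched for the para orientation ring B needs, and no copper coupling is needed for the ring B–ring C ether. On bonds formed per step it is stronger than the chosen route.
- Against it: the aryloxydiene in A1 is an acid-labile, polymerisable enol ether that must be installed on a hindered phenol oxygen, and the terminal ynone is a reactive acceptor. The cycloaddition across a long flexible tether has a low effective molarity and needs heat at high dilution, where both partners can decompose.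
- After the key step, A2 still needs aromatisation, removal of the benzylic ketone, three debenzylations and oxidation of ring A.
- The chosen route forms fewer bonds in its key step but delivers ring A at its final oxidation level, one deprotection from 28.

**Alternative 2:** the macrocycle is opened at the ring D oxygen–A4 bond of the quinone itself. In the seco compound A3, the ring D phenoxide would add to the bromine-bearing carbon A4 and expel bromide, giving A4, the ring C methoxymethyl ether of the target.
- For it: the ring closure is an intrinsically favourable addition–elimination at room temperature, with no strained ring, no ynol ether and no thermolysis. On mildness and likely step count it is equal to or better than the chosen route, and its endgame is equally short.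
- Against it: the macrocyclisation exposes a finished quinone to phenoxide and base. The phenoxide can also add at the unsubstituted A2, displace the A1 methoxy group, transfer an electron to the bromoquinone, or deprotonate the CH2 on A5.
- A3 also needs a regiodefined tetrasubstituted bromoquinone on a long chain, and A4 must be unmasked under acid with the aryloxyquinone present.
- The chosen route fixes the order of the four ring A substituents by the order of additions to a squarate, and the quinone never meets base or a nucleophile.

**Alternative 3:** the macrocycle is opened at the ring B oxygen–ring C bond. In the seco compound A5, anodic oxidation of the 2,6-dibromo-4-alkylphenolate of ring C would let the ring B phenol oxygen bond to a bromine-bearing ortho carbon. Zinc reduction of the bromodienone would then give A6.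
- For it: it forms the ortho-hydroxy diaryl ether directly, with the ring C hydroxyl free and no copper, which is more direct for that motif than the benzyl-to-silyl exchange used here.
- Against it: A5 holds three oxidisable arenes (the ring B phenol, the ring C phenolate and the trialkoxy ring A), so over-oxidation and carbon–carbon coupling compete with the wanted ether formation in a dilute macrocyclisation.
- A6 still needs debromination, two debenzylations and oxidation of ring A, and A5 already needs the hindered ring D–A4 ether on a hexasubstituted ring A.
- The chosen route closes its ring by a non-oxidative acylation-type reaction and forms the quinone without an external oxidant.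

Key step: step 13

## Route

Step 1
Reactants: 1 3-(hydroxymethyl)phenol
Product: 2 [(3-hydroxyphenyl)methyl]triphenylphosphonium bromide
Conditions: PPh3·HBr, MeCN, reflux
Reagents that add atoms: triphenylphosphine hydrobromide, Br.c1ccc(cc1)P(c1ccccc1)c1ccccc1
Why: Phosphonium salt formation: the acid converts the benzylic alcohol into a benzylic electrophile that quaternises triphenylphosphine; the phenol is inert and the salt should crystallise.

Step 2
Reactants: 3 3-bromo-4-hydroxybenzaldehyde
Product: 4 4-(benzyloxy)-3-bromobenzaldehyde
Conditions: BnBr, K2CO3, DMF, rt
Reagents that add atoms: benzyl bromide, BrCc1ccccc1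
Why: Williamson ether synthesis on an acidic phenol; benzyl survives the later basic copper coupling and is removed for free in the hydrogenation of step 5.

Step 3
Reactants: 2 [(3-hydroxyphenyl)methyl]triphenylphosphonium bromide; 4 4-(benzyloxy)-3-bromobenzaldehyde
Product: 7 1-(benzyloxy)-2-bromo-4-{2-[3-(methoxymethoxy)phenyl]ethenyl}benzene (E/Z mixture), via phenolate ylide 5 (not isolated), via stilbene phenolate 6 (not isolated)
Conditions: KOtBu (2.3 equiv), THF, 0 °C; then 4, 0 °C to rt; then MOMCl, 0 °C to rt
Reagents that add atoms: chloromethyl methyl ether, COCCl
Why: Wittig olefination with a semi-stabilised benzylic ylide that carries its phenol as the potassium salt, followed by O-alkylation of that phenolate in the same flask. Olefin geometry does not matter because step 5 saturates the double bond.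

Step 4
Reactants: 7 1-(benzyloxy)-2-bromo-4-{2-[3-(methoxymethoxy)phenyl]ethenyl}benzene; 8 2-(4-hydroxyphenyl)ethanol
Product: 9 2-{4-[2-(benzyloxy)-5-{2-[3-(methoxymethoxy)phenyl]ethenyl}phenoxy]phenyl}ethanol (E/Z mixture)
Conditions: CuI (10 mol %), picolinic acid (20 mol %), K3PO4, DMSO, 90 °C
Reagents that add atoms: none
Why: Ullmann-type diaryl ether synthesis with a monovalent copper catalyst. Under phosphate base only the phenol of 8 is deprotonated, so the aliphatic hydroxyl should stay unarylated; benzyl and methoxymethyl ethers tolerate the conditions.

Step 5
Reactants: 9 2-{4-[2-(benzyloxy)-5-{2-[3-(methoxymethoxy)phenyl]ethenyl}phenoxy]phenyl}ethanol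
Product: 10 2-[4-(2-hydroxyethyl)phenoxy]-4-{2-[3-(methoxymethoxy)phenyl]ethyl}phenol
Conditions: H2 (1 atm), Pd/C, EtOAc–EtOH, rt
Reagents that add atoms: none
Why: Catalytic hydrogenation saturates the stilbene and hydrogenolyses the benzyl ether in one operation; the acetal and the diaryl ether are inert.

Step 6
Reactants: 10 2-[4-(2-hydroxyethyl)phenoxy]-4-{2-[3-(methoxymethoxy)phenyl]ethyl}phenol
Product: 11 2-[4-(2-bromoethyl)phenoxy]-4-{2-[3-(methoxymethoxy)phenyl]ethyl}phenol
Conditions: CBr4, PPh3, CH2Cl2, 0 °C
Reagents that add atoms: carbon tetrabromide, BrC(Br)(Br)Br
Why: Appel bromination: only the primary alkoxyphosphonium ion can be displaced by bromide, so the phenol is recovered unchanged, and the near-neutral medium spares the acetal.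

Step 7
Reactants: 11 2-[4-(2-bromoethyl)phenoxy]-4-{2-[3-(methoxymethoxy)phenyl]ethyl}phenol
Product: 12 {2-[4-(2-bromoethyl)phenoxy]-4-{2-[3-(methoxymethoxy)phenyl]ethyl}phenoxy}tri(propan-2-yl)silane
Conditions: TIPSOTf, 2,6-lutidine, CH2Cl2, 0 °C
Reagents that add atoms: triisopropylsilyl trifluoromethanesulfonate, CC(C)[Si](OS(=O)(=O)C(F)(F)F)(C(C)C)C(C)C
Why: Silylation of the hindered ortho-aryloxy phenol with a silyl triflate and a hindered base, which does not alkylate with or eliminate the primary bromide. The bulky silyl ether is stable to Grignard formation, aqueous acid and acetylide.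

Step 8
Reactants: 12 {2-[4-(2-bromoethyl)phenoxy]-4-{2-[3-(methoxymethoxy)phenyl]ethyl}phenoxy}tri(propan-2-yl)silane; 13 3,4-di(propan-2-yloxy)cyclobut-3-ene-1,2-dione
Product: 15 4-hydroxy-2,3-di(propan-2-yloxy)-4-[2-(4-{5-[2-(3-(methoxymethoxy)phenyl)ethyl]-2-[tri(propan-2-yl)silyloxy]phenoxy}phenyl)ethyl]cyclobut-2-en-1-one (racemic), via Grignard reagent 14 (not isolated)
Conditions: Mg, THF, 35 °C; then added to 13, THF, −78 °C; aq. NH4Cl
Reagents that add atoms: none
Why: Magnesium insertion into the primary bromide and 1,2-addition of the Grignard reagent to one carbonyl of the squarate. At −78 °C with inverse addition the reaction should stop at the mono-adduct; the new carbinol centre is racemic and is lost in step 9.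

Step 9
Reactants: 15 4-hydroxy-2,3-di(propan-2-yloxy)-4-[2-(4-{5-[2-(3-(methoxymethoxy)phenyl)ethyl]-2-[tri(propan-2-yl)silyloxy]phenoxy}phenyl)ethyl]cyclobut-2-en-1-one
Product: 17 3-hydroxy-4-[2-(4-{5-[2-(3-hydroxyphenyl)ethyl]-2-[tri(propan-2-yl)silyloxy]phenoxy}phenyl)ethyl]cyclobut-3-ene-1,2-dione, via isopropoxy dione 16 (not isolated)
Conditions: 6 M HCl aq–THF (1:2), rt to 45 °C
Reagents that add atoms: water, O
Why: Acid-promoted rearrangement of the squarate 1,2-adduct to the 3-alkyl-4-alkoxycyclobutenedione, then hydrolysis of the remaining vinylogous ester and of the methoxymethyl acetal in the same medium. An aryl triisopropylsilyl ether is expected to resist these conditions.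

Step 10
Reactants: 17 3-hydroxy-4-[2-(4-{5-[2-(3-hydroxyphenyl)ethyl]-2-[tri(propan-2-yl)silyloxy]phenoxy}phenyl)ethyl]cyclobut-3-ene-1,2-dione
Product: 19 macrocyclic 3-aryloxy-4-alkylcyclobut-3-ene-1,2-dione (ring D oxygen on C3, ring B ethylene bridge on C4, 18-membered ring, ring C phenol as triisopropylsilyl ether), via chloro dione 18 (not isolated)
Conditions: (COCl)2 (1.1 equiv), DMF (cat.), CH2Cl2 (5 mM), 0 °C; then syringe-pump addition to iPr2NEt, CH2Cl2 (final 1 mM), rt
Reagents that add atoms: none
Why: The strongly acidic vinylogous acid is converted into its chloride as a carboxylic acid would be, while the unactivated phenol stays free in the absence of base (as in acid chloride formation from hydroxybenzoic acids). Slow addition to a hindered amine then lets the ring D phenol close the 18-membered ring by addition–elimination at the chlorine-bearing carbon; with chloride as leaving group the exchange is downhill, unlike exchange of an alkoxy group.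

Step 11
Reactants: 20 2-chloro-1,1-dimethoxyethane
Product: 22 methoxyethyne, via sodium methoxyacetylide 21 (not isolated)
Conditions: NaNH2 (3 equiv), NH3 (l), −33 °C; then cold brine; distilled into THF at −78 °C
Reagents that add atoms: none
Why: Twofold base-induced elimination (loss of methanol, then of HCl) and deprotonation give the sodium acetylide; protonation and distillation give the volatile ynol ether as a cold THF solution free of amine and alkoxide.

Step 12
Reactants: 19 macrocyclic 3-aryloxy-4-alkylcyclobut-3-ene-1,2-dione; 22 methoxyethyne
Product: 24 macrocyclic 2-alkyl-3-aryloxy-4-hydroxy-4-(methoxyethynyl)cyclobut-2-en-1-one (racemic; ring C phenol as triisopropylsilyl ether), via lithium methoxyacetylide 23 (not isolated)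
Conditions: n-BuLi, THF, −78 °C; then 19, −78 °C; aq. NH4Cl at −78 °C
Reagents that add atoms: none
Why: 1,2-Addition of a lithium acetylide to a cyclobutenedione. The carbonyl beside the aryloxy-bearing carbon is ketone-like and more electrophilic than the vinylogous ester carbonyl beside the alkyl-bearing carbon, so addition should occur there. The new carbinol centre is racemic and is destroyed in step 13.

Step 13
Reactants: 24 macrocyclic 2-alkyl-3-aryloxy-4-hydroxy-4-(methoxyethynyl)cyclobut-2-en-1-one
Product: 27 ring C triisopropylsilyl ether of the target quinone, via enynyl ketene 25 (not isolated), via benzenoid diradical 26 (not isolated)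
Conditions: PhMe (degassed, 2 mM), 80 to 110 °C
Reagents that add atoms: none
Why: Moore rearrangement: thermal conrotatory 4π ring opening breaks the bond between the carbonyl carbon (future A6) and the carbinol carbon (future A3), and the hydroxyl donor rotates outwards, so ketene 25 forms with the ketene and the methoxyalkyne cis on the A4=A3 double bond. The ketene carbon then bonds to the methoxy-bearing alkyne carbon (A6–A1), closing ring A in a six-membered mode with both alkyne carbons inside the new ring and giving diradical 26 (aryl radical at A2, oxygen radical on A6). Transfer of the hydroxyl hydrogen from the A3 oxygen to A2 collapses 26 to quinone 27. The closest known reaction type is the thermolysis of 4-alkynyl-4-hydroxycyclobutenones to 1,4-benzoquinones. No stereocentre is formed and the carbinol centre of 24 disappears, so the racemic precursor should give a single product. The step needs six-membered closure to beat five-membered exo closure to an alkylidenecyclopentenedione: the methoxy group gives an exocyclic vinyl radical none of the conjugative stabilisation that aryl, silyl or ester groups give, and only the six-membered path gains a benzenoid ring. Regiochemistry is not at stake here because it was fixed in 24 by the site of alkynylation, and the 18-membered ring only spans A4 and A5, which remain neighbours throughout. A methyl ynol ether has no β-hydrogen for retro-ene loss of an alkene, so the alkyne should survive the temperature.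

Step 14
Reactants: 27 ring C triisopropylsilyl ether of the target quinone
Product: 28 CNP0332646.0 (target quinone with free ring C phenol)
Conditions: TBAF, AcOH, THF, 0 °C
Reagents that add atoms: none
Why: Fluoride-induced cleavage of an aryl silyl ether; acetic acid buffers the phenoxide and the fluoride so that neither attacks the vinylogous esters of the quinone.

## Compound list

1 | 3-(hydroxymethyl)phenol | OCc1cccc(O)c1 | starting material
2 | [(3-hydroxyphenyl)methyl]triphenylphosphonium bromide | Oc1cccc(C[P+](c2ccccc2)(c2ccccc2)c2ccccc2)c1.[Br-] | intermediate
3 | 3-bromo-4-hydroxybenzaldehyde | O=Cc1ccc(O)c(Br)c1 | starting material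
4 | 4-(benzyloxy)-3-bromobenzaldehyde | O=Cc1ccc(OCc2ccccc2)c(Br)c1 | intermediate
5 | potassium 3-[(triphenyl-λ5-phosphanylidene)methyl]phenolate (phenolate ylide) | [K+].[O-]c1cccc(C=P(c2ccccc2)(c2ccccc2)c2ccccc2)c1 | intermediate
6 | potassium 3-{2-[4-(benzyloxy)-3-bromophenyl]ethenyl}phenolate (E/Z mixture) | [K+].[O-]c1cccc(C=Cc2ccc(OCc3ccccc3)c(Br)c2)c1 | intermediate
7 | 1-(benzyloxy)-2-bromo-4-{2-[3-(methoxymethoxy)phenyl]ethenyl}benzene (E/Z mixture) | COCOc1cccc(C=Cc2ccc(OCc3ccccc3)c(Br)c2)c1 | intermediate
8 | 2-(4-hydroxyphenyl)ethanol | OCCc1ccc(O)cc1 | starting material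
9 | 2-{4-[2-(benzyloxy)-5-{2-[3-(methoxymethoxy)phenyl]ethenyl}phenoxy]phenyl}ethanol (E/Z mixture) | OCCc1ccc(cc1)Oc1cc(C=Cc2cccc(OCOC)c2)ccc1OCc1ccccc1 | intermediate
10 | 2-[4-(2-hydroxyethyl)phenoxy]-4-{2-[3-(methoxymethoxy)phenyl]ethyl}phenol | OCCc1ccc(cc1)Oc1cc(CCc2cccc(OCOC)c2)ccc1O | intermediate
11 | 2-[4-(2-bromoethyl)phenoxy]-4-{2-[3-(methoxymethoxy)phenyl]ethyl}phenol | BrCCc1ccc(cc1)Oc1cc(CCc2cccc(OCOC)c2)ccc1O | intermediate
12 | {2-[4-(2-bromoethyl)phenoxy]-4-{2-[3-(methoxymethoxy)phenyl]ethyl}phenoxy}tri(propan-2-yl)silane | BrCCc1ccc(cc1)Oc1cc(CCc2cccc(OCOC)c2)ccc1O[Si](C(C)C)(C(C)C)C(C)C | intermediate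
13 | 3,4-di(propan-2-yloxy)cyclobut-3-ene-1,2-dione (diisopropyl squarate) | CC(C)OC1=C(OC(C)C)C(=O)C1=O | starting material
14 | Grignard reagent from 12 (bromomagnesium on the ethyl chain of ring B) | Br[Mg]CCc1ccc(cc1)Oc1cc(CCc2cccc(OCOC)c2)ccc1O[Si](C(C)C)(C(C)C)C(C)C | intermediate
15 | squarate mono-adduct: 4-hydroxy-2,3-di(propan-2-yloxy)-4-(2-arylethyl)cyclobut-2-en-1-one, racemic | CC(C)OC1=C(OC(C)C)C(O)(CCc2ccc(cc2)Oc2cc(CCc3cccc(OCOC)c3)ccc2O[Si](C(C)C)(C(C)C)C(C)C)C1=O | intermediate
16 | 3-(propan-2-yloxy)-4-(2-arylethyl)cyclobut-3-ene-1,2-dione, ring D still as methoxymethyl ether | CC(C)OC1=C(CCc2ccc(cc2)Oc2cc(CCc3cccc(OCOC)c3)ccc2O[Si](C(C)C)(C(C)C)C(C)C)C(=O)C1=O | intermediate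
17 | 3-hydroxy-4-[2-(4-{5-[2-(3-hydroxyphenyl)ethyl]-2-[tri(propan-2-yl)silyloxy]phenoxy}phenyl)ethyl]cyclobut-3-ene-1,2-dione | OC1=C(CCc2ccc(cc2)Oc2cc(CCc3cccc(O)c3)ccc2O[Si](C(C)C)(C(C)C)C(C)C)C(=O)C1=O | intermediate
18 | 3-chloro analogue of 17 (chloro dione, free ring D phenol) | ClC1=C(CCc2ccc(cc2)Oc2cc(CCc3cccc(O)c3)ccc2O[Si](C(C)C)(C(C)C)C(C)C)C(=O)C1=O | intermediate
19 | macrocyclic 3-aryloxy-4-alkylcyclobut-3-ene-1,2-dione (18-membered ring, ring C triisopropylsilyl ether) | O=C1C(=O)C2=C1CCc1ccc(cc1)Oc1cc(ccc1O[Si](C(C)C)(C(C)C)C(C)C)CCc1cccc(c1)O2 | intermediate
20 | 2-chloro-1,1-dimethoxyethane | COC(CCl)OC | starting material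
21 | sodium methoxyacetylide | [Na+].[C-]#COC | intermediate
22 | methoxyethyne | COC#C | intermediate
23 | lithium methoxyacetylide | [Li]C#COC | intermediate
24 | macrocyclic 2-alkyl-3-aryloxy-4-hydroxy-4-(methoxyethynyl)cyclobut-2-en-1-one, racemic, ring C triisopropylsilyl ether | COC#CC1(O)C(=O)C(CCc3ccc(cc3)Oc3cc(ccc3O[Si](C(C)C)(C(C)C)C(C)C)CCc3cccc(c3)O2)=C12 | intermediate
25 | macrocyclic (Z)-enynyl ketene (ketene carbon is the future A6; hydroxyl trans to the ketene-bearing carbon) | O=C=C(CCc1ccc(cc1)Oc1cc(ccc1O[Si](C(C)C)(C(C)C)C(C)C)CCc1cccc(c1)O2)/C2=C(/O)C#COC | intermediate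
26 | benzenoid diradical (carbon radical at A2, oxygen radical on A6, hydroxyl on A3) | COC1=[C]C(O)=C2C(CCc3ccc(cc3)Oc3cc(ccc3O[Si](C(C)C)(C(C)C)C(C)C)CCc3cccc(c3)O2)=C1[O] | intermediate
27 | ring C triisopropylsilyl ether of the target quinone | COC1=CC(=O)C2=C(CCc3ccc(cc3)Oc3cc(ccc3O[Si](C(C)C)(C(C)C)C(C)C)CCc3cccc(c3)O2)C1=O | intermediate
28 | CNP0332646.0 | COC1=CC(=O)C2=C(CCc3ccc(cc3)Oc3cc(ccc3O)CCc3cccc(c3)O2)C1=O | target

## Step count and risk

Total: 14 steps. Longest linear sequence: 12 steps (steps 2 to 10 and 12 to 14, from 3).

**Step 13 (key step).** The most likely failure is five-membered closure of ketene 25: the alkyne carbon remote from oxygen is the nucleophilic end of an ynol ether and can attack the ketene carbon in a polar sense, leading to an alkylidenecyclopentenedione. Slow decomposition of the ynol ether before ring opening is the second risk. The fallback replaces the alkyne by an alkene, so that ring A closes by a 6π electrocyclisation with no five-membered option. It sets out from 19. (Z)-2-methoxyethenyllithium F1, made from (Z)-1-bromo-2-methoxyethene and t-BuLi in Et2O at −78 °C, is added to the ketone-like carbonyl of 19 to give the 4-hydroxy-4-[(Z)-2-methoxyethenyl]cyclobutenone F2. Thermolysis in toluene or xylene should give, through the dienyl ketene and tautomerisation, the macrocyclic methoxyhydroquinone F3. Oxidation with Ag2O in Et2O returns to the route at 27.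

**Step 10.** Intermolecular acylation of the free ring D phenol (oligomer formation) can set in while chloride 18 is made or before it meets the base, and the phenol can be acylated by the chlorinating agent. The fallback keeps the phenol masked until ring closure. It sets out from 17. Silylation with TESCl and imidazole gives the bis(triethylsilyl) derivative F4, with a silyl vinylogous ester and a ring D silyl ether. Oxalyl chloride with catalytic DMF converts the silyl ester directly into the chloro dione with ring D triethylsilyl ether F5. Slow addition of F5 to anhydrous CsF in MeCN at high dilution should release the unhindered ring D phenoxide, ahead of the hindered ring C silyl ether, and close the ring, returning at 19.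

**Step 12.** The acetylide can attack the aryloxy-bearing carbon and expel the ring D phenoxide (opening of the macrocycle). It can also add at the vinylogous ester carbonyl or deprotonate the CH2 beside the four-membered ring. The fallback changes the nucleophile from a lithium to a cerium reagent, which is less basic, more oxophilic and confined to carbonyl addition. It sets out from 22 and 19. Acetylide 23 is transmetalated with anhydrous CeCl3 in THF at −78 °C to dichlorocerium methoxyacetylide F6, which is added to 19 and returns at 24.

**Step 9.** Hydrolysis of the isopropyl vinylogous ester may need heating long enough to erode the ring C silyl ether, or may stop at 16. The fallback uses a squarate whose ester falls by acidolysis without water or heat. It sets out from 12. Grignard reagent 14 is added to 3,4-di-tert-butoxycyclobut-3-ene-1,2-dione at −78 °C to give the di-tert-butoxy adduct F7. TFA in CH2Cl2 at 0 °C to rt should bring about rearrangement, loss of both tert-butyl groups and cleavage of the acetal, returning at 17.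

**Step 4.** Coupling at the hindered, electron-rich aryl bromide may be slow, so that reduction of the carbon–bromine bond or arylation of the aliphatic hydroxyl competes. The fallback reverses the polarity of ring C. It sets out from 7. Miyaura borylation (B2pin2, Pd(dppf)Cl2, KOAc, dioxane, 80 °C) gives the pinacol boronate F8. Chan–Lam coupling of F8 with 8 (Cu(OAc)2, pyridine, 4 Å sieves, air, MeCN) is selective for the phenol and returns at 9.

## Further compounds

F1 | step 13 | (Z)-2-methoxyethenyllithium | [Li]/C=C\OC
F2 | step 13 | macrocyclic 2-alkyl-3-aryloxy-4-hydroxy-4-[(Z)-2-methoxyethenyl]cyclobut-2-en-1-one, racemic, ring C triisopropylsilyl ether | CO/C=C\C1(O)C(=O)C(CCc3ccc(cc3)Oc3cc(ccc3O[Si](C(C)C)(C(C)C)C(C)C)CCc3cccc(c3)O2)=C12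
F3 | step 13 | macrocyclic methoxyhydroquinone (ring A at the hydroquinone level, ring C triisopropylsilyl ether) | COc1cc(O)c2c(CCc3ccc(cc3)Oc3cc(ccc3O[Si](C(C)C)(C(C)C)C(C)C)CCc3cccc(c3)O2)c1O
F4 | step 10 | bis(triethylsilyl) derivative of 17 (silyl vinylogous ester and ring D silyl ether) | CC[Si](CC)(CC)OC1=C(CCc2ccc(cc2)Oc2cc(CCc3cccc(O[Si](CC)(CC)CC)c3)ccc2O[Si](C(C)C)(C(C)C)C(C)C)C(=O)C1=O
F5 | step 10 | chloro dione with ring D triethylsilyl ether | ClC1=C(CCc2ccc(cc2)Oc2cc(CCc3cccc(O[Si](CC)(CC)CC)c3)ccc2O[Si](C(C)C)(C(C)C)C(C)C)C(=O)C1=O
F6 | step 12 | dichlorocerium methoxyacetylide | COC#C[Ce](Cl)Cl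
F7 | step 9 | di-tert-butoxy squarate mono-adduct, racemic | CC(C)(C)OC1=C(OC(C)(C)C)C(O)(CCc2ccc(cc2)Oc2cc(CCc3cccc(OCOC)c3)ccc2O[Si](C(C)C)(C(C)C)C(C)C)C1=O
F8 | step 4 | pinacol boronate of 7 (boron in place of bromine, E/Z mixture) | COCOc1cccc(C=Cc2ccc(OCc3ccccc3)c(B3OC(C)(C)C(C)(C)O3)c2)c1
A1 | alternative 1 | seco precursor with 2-aryloxybuta-1,3-diene on ring C oxygen and ethynyl ketone on the ring A side chain | COc1cc(OCc2ccccc2)c(Oc2cccc(CCc3ccc(OCc4ccccc4)c(OC(=C)C=C)c3)c2)c(CC(=O)C#C)c1OCc1ccccc1
A2 | alternative 1 | macrocyclic cyclohexa-1,4-diene with benzylic ketone (ring B at the dihydroarene level) | COc1cc(OCc2ccccc2)c2c(CC(=O)C3=CCC(=CC3)Oc3cc(ccc3OCc3ccccc3)CCc3cccc(c3)O2)c1OCc1ccccc1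
A3 | alternative 2 | seco 2-bromo-3-alkyl-5-methoxy-1,4-benzoquinone with free ring D phenol and ring C methoxymethyl ether | COC1=CC(=O)C(Br)=C(CCc2ccc(cc2)Oc2cc(CCc3cccc(O)c3)ccc2OCOC)C1=O
A4 | alternative 2 | ring C methoxymethyl ether of the target quinone | COC1=CC(=O)C2=C(CCc3ccc(cc3)Oc3cc(ccc3OCOC)CCc3cccc(c3)O2)C1=O
A5 | alternative 3 | seco compound with ring C 2,6-dibromo-4-alkylphenol, free ring B phenol and ring A dibenzyl hydroquinone ether | COc1cc(OCc2ccccc2)c(Oc2cccc(CCc3cc(Br)c(O)c(Br)c3)c2)c(CCc2ccc(O)cc2)c1OCc1ccccc1
A6 | alternative 3 | macrocycle with free ring C phenol, one residual ortho bromine and ring A as dibenzyl hydroquinone ether | COc1cc(OCc2ccccc2)c2c(CCc3ccc(cc3)Oc3cc(cc(Br)c3O)CCc3cccc(c3)O2)c1OCc1ccccc1
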